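Whatever substrate is left in these flasks tells you the mono adduct beside it, as long as the ratio of the two additions holds, so you need one ratio and one pace. Thursday's mono adduct stands still between 40.0 s and 60.0 s (52.0%, then 51.6%), and a standstill means that substrate left equals the ratio times mono adduct. Substrate over mono adduct there reads 0.458: the speed of the second addition over the first at equal amounts, the selectivity factor r. With s the fraction of substrate left, mono adduct = (s^r − s)/(1 − r). On Monday's last reading this gives 51.6% against 51.8% read.

| setting | Monday's | Thursday's | ochre | amber | violet |
|---|---|---|---|---|---|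
| substrate | 0.34 M | 0.25 M | 0.50 M | 0.50 M | 0.50 M |
| partner | 0.40 M | 0.40 M | 0.400 M | 1.25 M | 2.00 M |
| remark | run made earlier | run made earlier |  |  |  |
| time |  |  | 4.0 min | 4.0 min | 4.0 min |

| run | time / s | mono adduct / % | bis adduct / % |
|---|---|---|---|
| Monday's | 10.0 | 32.6 | 3.9 |
| Monday's | 30.0 | 48.0 | 13.1 |
| Monday's | 50.0 | 50.8 | 18.4 |
| Monday's | 80.0 | 51.8 | 23.4 |
| Thursday's | 20.0 | 45.5 | 9.5 |
| Thursday's | 40.0 | 52.0 | 21.0 |
| Thursday's | 60.0 | 51.6 | 27.9 |
| Thursday's | 80.0 | 50.9 | 33.0 |

(each reading ± 0.5 percentage points)

1. how much mono adduct is there at the end, in percent of the substrate charged: for each flask in turn (ochre, amber, violet)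

Now the pace of substrate, which I take as a constant times the partner left by the balance of the two adducts. Monday's first 10.0 s read the constant as 0.137 /M/s, but between 50.0 s and 80.0 s as 0.0865 /M/s, a brake of 1.58 once bis adduct stands.

In ochre I let the pace stop with the partner charge. Mono adduct takes one partner and bis adduct two, so with mono adduct near its plateau, substrate ends near 34.1%, and my rule gives 49.8%.

In amber I take the start pace of 0.171 /s down, by the partner balance and Monday's brake, to 0.0216 /s. That late pace over the whole time puts mono adduct at 16.1%, a rough estimate of my own, and the start runs faster than this late pace.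

In violet, supposing each bis adduct holds one more partner, 0.500 M of partner stays free, and that pace over the whole time puts mono adduct near 0.0980%, again my own estimate.

The forecast, reading the brake as “bis adduct tying up partner”, gives 49.5%, 12% and 0.05%, close to mine in ochre and lower than my estimates in amber and in violet.

The flasks give 49.6%, 10.3% and 0.0104%. Ochre ends with partner, the limiting reagent, at 0.10% of its charge and substrate at 35%.

    substrate + partner → mono adduct (k = 0.140 /M/s)
    partner + bis adduct ⇌ idle adduct, settled at all times (K = 14.0 /M)
    partner + mono adduct → bis adduct (k = 0.0630 /M/s)

Put ochre's substrate into the rule with r at 0.458 and you get 49.5% of mono adduct. Amber's 0.18% of substrate gives 9.88%, beside the 10.3% that stands in amber.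

The readings stem from a simulated flask with made-up constants, and the scatter is random.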